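Assumption: the target, 4,6-dibromo-2-(2,4-dibromo-6-methoxyphenoxy)phenol, has no stereocentre and no configurationally stable axis, so "single enantiomer" needs no stereocontrol.

**Retrosynthetic overview**
- The obvious Ullmann/SNAr aryl-halide etherification is avoided. The diaryl ether C–O bond is made by O–H insertion of a ring-B carbene into the ring-A phenol, so all four C–Br bonds are bystanders.
- Target 5 ⇒ phenol 2 (ring A, nucleophile) + o-quinone diazide 4 (ring B, carbene precursor; the diazo carbon becomes C2–OAr and the C=O becomes the free OH).
- 4 ⇒ diazotisation of commercial 2-amino-4,6-dibromophenol 3, which already carries the ring-B bromine pattern.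
- 2 ⇒ ortho-bromination of commercial 4-bromoguaiacol 1.
- No ring is formed: both benzene rings are bought intact; ring B is joined to ring A in the last step.

**Route**

Step 1
Reactants: 1 4-bromo-2-methoxyphenol
Product: 2 2,4-dibromo-6-methoxyphenol
Conditions: NBS (1.05 equiv), i-Pr2NH (10 mol%), CH2Cl2, 0 °C to rt
Reagents that add atoms: N-bromosuccinimide, O=C1CCC(=O)N1Br
Why: Electrophilic aromatic bromination in which the free OH is the dominant director, its para position is already blocked, and the amine-mediated NBS protocol delivers Br ortho to OH (C6) rather than para to OMe (C5); no stereocentre is formed.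

Step 2
Reactants: 3 2-amino-4,6-dibromophenol
Product: 4 3,5-dibromo-2-oxidobenzenediazonium (= 2,4-dibromo-6-diazocyclohexa-2,4-dien-1-one, the o-quinone diazide)
Conditions: t-BuONO (1.3 equiv), AcOH (cat.), MeCN, 0 °C, dark, 3 added slowly; precipitate with cold Et2O, filter, do not heat or grind, small batches, use at once
Reagents that add atoms: tert-butyl nitrite, CC(C)(C)ON=O
Why: Diazotisation of an o-aminophenol with an alkyl nitrite, where the acidic dibromophenol OH loses its proton as the diazonium forms to give the neutral, halogen-stabilised diazonium phenolate (o-quinone diazide); no stereocentre is formed.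

Step 3
Reactants: 2 2,4-dibromo-6-methoxyphenol (2 equiv, excess recovered); 4 3,5-dibromo-2-oxidobenzenediazonium
Product: 5 4,6-dibromo-2-(2,4-dibromo-6-methoxyphenoxy)phenol (target)
Conditions: Rh2(OAc)4 (2 mol%), 4 Å MS, ClCH2CH2Cl, 60 °C, dark, 4 added over 3 h by syringe pump (no arene or alcohol solvent)
Reagents that add atoms: none
Why: Proposed new method: Rh(II) takes N2 from the diazo-oxide to give an electrophilic 2-oxocyclohexadienylidene carbenoid at C2 of ring B, the phenol oxygen of 2 adds to it (the ortho/para carbons of 2 carry Br, Br and OMe, so azo coupling and C-arylation are blocked), and the oxonium ylide transfers its proton to the enolate oxygen, which aromatises ring B to the 2-aryloxyphenol, while metal binding suppresses the Wolff ring contraction of the free carbene and slow addition limits carbene dimerisation and insertion into the product OH; the closest known reaction type is Rh(II)-carbenoid O–H insertion of phenols and alcohols into α-diazo ketones and diazonaphthoquinones.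

**Compound list**
1 | 4-bromo-2-methoxyphenol (4-bromoguaiacol) | COc1cc(Br)ccc1O | starting material
2 | 2,4-dibromo-6-methoxyphenol | COc1cc(Br)cc(Br)c1O | intermediate
3 | 2-amino-4,6-dibromophenol | Nc1cc(Br)cc(Br)c1O | starting material
4 | 3,5-dibromo-2-oxidobenzenediazonium (2,4-dibromo-6-diazocyclohexa-2,4-dien-1-one) | [O-]c1c(Br)cc(Br)cc1[N+]#N | intermediate
5 | 4,6-dibromo-2-(2,4-dibromo-6-methoxyphenoxy)phenol | COc1cc(Br)cc(Br)c1Oc1cc(Br)cc(Br)c1O | target

**Step count**
Total steps: 3. Longest linear sequence: 2 steps (step 1 → step 3, or step 2 → step 3).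

**Steps most likely to fail, with fallbacks**

Step 3 (highest risk: Wolff rearrangement, carbene dimerisation, or poor capture by the hindered, weakly nucleophilic phenol). The fallback sets out from 2 and comes back at 5, building ring B de novo from a cyclohexanone so that the ether bond is made by SN2 at sp3 carbon. Phenol 2 is alkylated with 2-chlorocyclohexanone (K2CO3, cat. KI, DMF, 60 °C) to give rac-2-(2,4-dibromo-6-methoxyphenoxy)cyclohexan-1-one F1. The ketone ring is then dehydrogenated to the arene (cat. I2, DMSO, 100 °C, a halogen-tolerant aromatisation) to give 2-(2,4-dibromo-6-methoxyphenoxy)phenol F2. NBS (2.05 equiv, MeCN, 0 °C) brominates only the free-phenol ring, para and ortho to OH, because ring A is an anisole deactivated by two bromines; this gives 5.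

Step 2 (risk: oxidation or triazene formation from the aminophenol during nitrosation, and limited stability of the isolated diazo-oxide). The fallback sets out from 2 and comes back at 5, abandoning the diazo partner for a classical SNAr/Baeyer–Villiger sequence. Phenoxide 2 displaces fluoride from 4-bromo-2-fluorobenzaldehyde (K2CO3, DMAc, 120 °C; F ortho to CHO reacts far faster than Br) to give 4-bromo-2-(2,4-dibromo-6-methoxyphenoxy)benzaldehyde F3. Baeyer–Villiger oxidation (mCPBA, CH2Cl2, rt) gives 4-bromo-2-(2,4-dibromo-6-methoxyphenoxy)phenyl formate F4. Hydrolysis (KOH, MeOH/H2O) gives 4-bromo-2-(2,4-dibromo-6-methoxyphenoxy)phenol F5. One equivalent of NBS (cat. i-Pr2NH, CH2Cl2) then brominates the only open position ortho to the free OH to give 5.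

Step 1 (lowest risk: some bromination para to OMe at C5, or over-bromination). The fallback sets out from 4 and comes back at 2, making the C–OMe bond instead of the C–Br bond. Quinone diazide 4 is decomposed with Rh2(OAc)4 (1 mol%) in MeOH/ClCH2CH2Cl at 50 °C; O–H insertion of methanol gives 2 directly. The bromine pattern is then fixed by aminophenol 3, which becomes the source of both rings. This fallback makes no compound outside the list (F0).

Further compounds
F1 | step 3 | rac-2-(2,4-dibromo-6-methoxyphenoxy)cyclohexan-1-one | COc1cc(Br)cc(Br)c1OC1CCCCC1=O
F2 | step 3 | 2-(2,4-dibromo-6-methoxyphenoxy)phenol | COc1cc(Br)cc(Br)c1Oc1ccccc1O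
F3 | step 2 | 4-bromo-2-(2,4-dibromo-6-methoxyphenoxy)benzaldehyde | COc1cc(Br)cc(Br)c1Oc1cc(Br)ccc1C=O
F4 | step 2 | 4-bromo-2-(2,4-dibromo-6-methoxyphenoxy)phenyl formate | COc1cc(Br)cc(Br)c1Oc1cc(Br)ccc1OC=O
F5 | step 2 | 4-bromo-2-(2,4-dibromo-6-methoxyphenoxy)phenol | COc1cc(Br)cc(Br)c1Oc1cc(Br)ccc1O
F0 | step 1 | none | none
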